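**Retrosynthetic overview**

1. Target 32 ⇐ desilylation and dehydration ⇐ intermolecular aldol addition of the lithium enolate of methyl ketone 24 to the ring ketone of pyrandione 28 (key C–C bond of the dienone arm).
2. 24 ⇐ acyl Stille coupling with a 3-furylstannane ⇐ methyl glycidate 20 ⇐ opening of epoxy δ-lactone 18 ⇐ epoxidation of unsaturated lactone 17 ⇐ intramolecular SmI2 Reformatsky reaction and dehydration of bromoacetate 15.
3. Fully substituted cyclohexanone 14 ⇐ (S)-carvone 1: two α′-alkylations (CH3, CH2OBn), vinyl conjugate addition with acetaldehyde aldol trapping, Wacker oxidation, excision of the isopropenyl control group, CBS reduction.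
4. 28 ⇐ Achmatowicz rearrangement and Jones oxidation of 2-(furan-2-yl)propan-2-ol 26 ⇐ 2-acetylfuran 25.
5. Ring order: the cyclohexane comes from the chiral pool; a temporary δ-lactone is closed on it, epoxidised and opened again; the pyranone ring is made separately and attached last.

Convention: ring carbons keep carvone numbering (C1 ring carbonyl, C2 methyl-bearing carbon, C3, C4, C5 isopropenyl-bearing carbon, C6); β is the ring face that carries the C2 methyl group in 7, α is the opposite face.

Assumption: centres that are oxidised or eliminated later (the side-chain carbinol on C2 from step 3, the carbinol carbons of 16 and 30, the peroxyketal carbon of 10, the lactol carbon of 27) are carried as epimer mixtures and written without a descriptor.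

**Route**

Step 1
Reactants: 1 (S)-(+)-carvone
Product: 3 trans-6-methylcarvone, via lithium dienolate 2 (not isolated)
Conditions: LiN(iPr)2, THF, −78 °C; then MeI, −78 to 0 °C
Reagents that add atoms: iodomethane, CI
Why: Enolate alkylation in which LiN(iPr)2 removes the kinetic α′ proton at C6 and the cross-conjugated lithium dienolate is C-methylated, the new C6 centre (mainly trans to isopropenyl) being planarised again in step 2 so that its configuration does not matter.

Step 2
Reactants: 3 trans-6-methylcarvone
Product: 5 6β-(benzyloxymethyl)-6α-methylcarvone, via lithium dienolate 4 (not isolated)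
Conditions: LiN(iPr)2, THF, −78 to −20 °C; then DMPU, BnOCH2Cl, −78 to 0 °C
Reagents that add atoms: benzyl chloromethyl ether, ClCOCc1ccccc1
Why: Second α′ enolate alkylation in which the fully substituted dienolate takes up BnOCH2Cl on the face opposite the neighbouring C5 isopropenyl group (1,2-induction), which sets the C6 quaternary centre with CH2OBn trans and methyl cis to isopropenyl.

Step 3
Reactants: 5 6β-(benzyloxymethyl)-6α-methylcarvone
Product: 7 3β-vinyl-2α-(1-hydroxyethyl) ketone, via magnesium enolate 6 (not isolated)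
Conditions: CH2=CHMgBr, CuBr·SMe2 (15 mol %), THF, −40 °C; then CH3CHO, −78 °C; then H2O
Reagents that add atoms: vinylmagnesium bromide, C=C[Mg]Br; acetaldehyde, CC=O
Why: Copper-catalysed conjugate addition followed by aldol trapping, in which the vinyl group adds to C3 anti to the C5 isopropenyl group and the magnesium enolate then adds to acetaldehyde through its face anti to the new vinyl group, which sets the C2 quaternary centre (methyl cis to vinyl) while the side-chain carbinol forms as an inconsequential epimer mixture.

Step 4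
Reactants: 7 3β-vinyl-2α-(1-hydroxyethyl) ketone
Product: 8 acetate of 7
Conditions: Ac2O, pyridine, 4-(dimethylamino)pyridine (10 mol %), CH2Cl2, rt
Reagents that add atoms: acetic anhydride, CC(=O)OC(C)=O
Why: Esterification under nucleophilic catalysis caps the retro-aldol-prone β-hydroxy ketone as an acetate that survives every step up to the saponification in step 14, without touching a stereocentre.

Step 5
Reactants: 8 acetate of 7
Product: 9 3β-acetyl ketone
Conditions: PdCl2 (10 mol %), CuCl, O2 (1 atm), DMF/H2O 7:1, rt
Reagents that add atoms: water, O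
Why: Tsuji–Wacker oxidation in which only the monosubstituted vinyl group is attacked by water at its internal carbon on palladium to give the methyl ketone, the 1,1-disubstituted isopropenyl group being inert, and no stereocentre is formed.

Step 6
Reactants: 9 3β-acetyl ketone
Product: 11 de-isopropenylated diketone, via methoxy hydroperoxide 10 (not isolated)
Conditions: O3, MeOH, −78 °C; then FeSO4·7H2O, PhSH, −78 °C to rt
Reagents that add atoms: none
Why: Ozonolytic hydrodealkenylation in which ozonolysis in methanol gives the α-methoxy hydroperoxide, FeSO4 cleaves the O–O bond by single-electron transfer, the alkoxy radical expels methyl acetate by β-scission and the secondary ring radical is reduced by PhSH, so the isopropenyl group is excised after it has directed the formation of C3 and C6 and C5 becomes a CH2 group.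

Step 7
Reactants: 11 de-isopropenylated diketone
Product: 12 (R)-carbinol
Conditions: (S)-1-methyl-3,3-diphenyltetrahydro-1H,3H-pyrrolo[1,2-c][1,3,2]oxazaborole (20 mol %), BH3·SMe2, THF, −30 °C; then H2O
Reagents that add atoms: none
Why: Corey–Bakshi–Shibata reduction in which the ring ketone flanked by two quaternary carbons is inert and the methyl ketone is reduced under reagent control, the (S)-oxazaborolidine delivering hydride to the face that gives the (R)-carbinol (ring residue as large group and methyl as small group).

Step 8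
Reactants: 12 (R)-carbinol
Product: 13 TBS ether
Conditions: TBSOTf, 2,6-lutidine, CH2Cl2, −78 to 0 °C
Reagents that add atoms: tert-butyldimethylsilyl triflate, CC(C)(C)[Si](C)(C)OS(=O)(=O)C(F)(F)F
Why: Silyl ether formation with the reactive triflate protects the new secondary alcohol for the rest of the route, and the ketone cannot form a silyl enol ether because both of its α carbons are quaternary.

Step 9
Reactants: 13 TBS ether
Product: 14 6β-hydroxymethyl ketone
Conditions: H2 (1 atm), Pd/C, EtOAc, rt
Reagents that add atoms: none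
Why: Hydrogenolysis of the benzyl ether over Pd/C is clean here because the molecule contains no alkene or furan, and it frees the primary alcohol on C6 that will tether the next carbon–carbon bond formation.

Step 10
Reactants: 14 6β-hydroxymethyl ketone
Product: 15 bromoacetate
Conditions: BrCH2COBr, pyridine, CH2Cl2, 0 °C
Reagents that add atoms: bromoacetyl bromide, BrCC(Br)=O
Why: O-Acylation of the unhindered primary alcohol with the acid bromide gives the α-bromo ester needed for the Reformatsky step without affecting the acetate or the silyl ether.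

Step 11
Reactants: 15 bromoacetate
Product: 16 β-hydroxy δ-lactone
Conditions: SmI2, THF, −78 °C to rt; then H2O
Reagents that add atoms: none
Why: Intramolecular samarium Reformatsky reaction in which SmI2 reduces the C–Br bond to a samarium enolate that is tethered next to the hindered ring carbonyl and adds to it through a six-membered chelated transition state to give the β-hydroxy δ-lactone, whose new tertiary carbinol centre is destroyed in step 12.

Step 12
Reactants: 16 β-hydroxy δ-lactone
Product: 17 unsaturated δ-lactone
Conditions: SOCl2, pyridine, 0 °C to rt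
Reagents that add atoms: none
Why: Dehydration through the chlorosulfite (E2 or E1cB with pyridine) can only proceed towards the acidic lactone α-CH2 because both other neighbours of the carbinol are quaternary, which gives the conjugated δ-lactone in which the ring fixes the alkene geometry with the carbonyl carbon cis to C6.

Step 13
Reactants: 17 unsaturated δ-lactone
Product: 18 β-epoxy δ-lactone
Conditions: dimethyldioxirane (acetone solution), CH2Cl2, 0 °C to rt
Reagents that add atoms: dimethyldioxirane, CC1(C)OO1
Why: Electrophilic epoxidation with dimethyldioxirane (neutral conditions suited to an electron-poor trisubstituted alkene) is expected on the β face because the α face of the lactone ring is screened by the pseudoaxial C6 methyl and the C2 acetoxyethyl arm, and the cis ring fusion fixes the relative configuration of the two epoxide carbons.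

Step 14
Reactants: 18 β-epoxy δ-lactone
Product: 20 methyl glycidate diol, via lithium glycidate 19 (not isolated)
Conditions: LiOH·H2O, THF/MeOH/H2O, 40 °C; evaporate; then MeI, DMF, rt (product used at once)
Reagents that add atoms: lithium hydroxide, [Li+].[OH-]; iodomethane, CI
Why: Saponification opens the δ-lactone to the lithium carboxylate and cleaves the acetate, and SN2 O-methylation of the carboxylate with MeI then gives the methyl glycidate without ever generating the free hydroxy acid that would relactonise, all stereocentres being untouched.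

Step 15
Reactants: 20 methyl glycidate diol
Product: 21 keto aldehyde
Conditions: Dess–Martin periodinane, CH2Cl2, 0 °C to rt
Reagents that add atoms: none
Why: Dess–Martin oxidation converts the neopentyl primary alcohol into the aldehyde and the epimeric side-chain carbinol into the methyl ketone under non-basic conditions, which removes the stereocentre that was carried as a mixture.

Step 16
Reactants: 21 keto aldehyde
Product: 22 keto acid
Conditions: NaClO2, NaH2PO4, 2-methyl-2-butene, t-BuOH/H2O, 0 °C to rt
Reagents that add atoms: sodium chlorite, [Na+].[O-]Cl=O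
Why: Pinnick oxidation (chlorous acid with an alkene scavenger for HOCl) takes the non-enolisable aldehyde to the carboxylic acid without affecting the methyl ketone, the epoxide or the silyl ether.

Step 17
Reactants: 22 keto acid
Product: 24 furyl ketone, via acid chloride 23 (not isolated)
Conditions: 1-chloro-N,N,2-trimethylprop-1-en-1-amine, CH2Cl2, 0 °C to rt; then 3-(tributylstannyl)furan, PdCl2(PPh3)2 (5 mol %), toluene, 70 °C
Reagents that add atoms: 3-(tributylstannyl)furan, CCCC[Sn](CCCC)(CCCC)c1ccoc1
Why: Acyl chloride formation under neutral conditions with the α-chloroenamine followed by a Migita–Kosugi–Stille acylation with the 3-furylstannane installs the furyl ketone chemoselectively, since neither stage involves a base or a nucleophile that could attack the methyl ketone, the glycidic ester or the epoxide.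

Step 18
Reactants: 25 2-acetylfuran
Product: 26 2-(furan-2-yl)propan-2-ol
Conditions: CH3MgBr, THF, 0 °C; then H2O
Reagents that add atoms: methylmagnesium bromide, C[Mg]Br
Why: Grignard addition of CH3MgBr to the ketone gives the tertiary furyl carbinol.

Step 19
Reactants: 26 2-(furan-2-yl)propan-2-ol
Product: 27 6-hydroxy-2,2-dimethyl-2H-pyran-3(6H)-one
Conditions: mCPBA, CH2Cl2, 0 °C to rt
Reagents that add atoms: 3-chloroperoxybenzoic acid, OOC(=O)c1cccc(Cl)c1
Why: Achmatowicz rearrangement in which epoxidation of the furan, ring opening to the ene-dione and recyclisation of the tertiary hydroxyl give the 6-hydroxy-2H-pyran-3(6H)-one as a racemic lactol whose stereocentre is removed in step 20.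

Step 20
Reactants: 27 6-hydroxy-2,2-dimethyl-2H-pyran-3(6H)-one
Product: 28 6,6-dimethyl-2H-pyran-2,5(6H)-dione
Conditions: CrO3, H2SO4, acetone, 0 °C
Reagents that add atoms: none
Why: Jones oxidation of the lactol gives the lactone, which leaves the ring ketone as the only ketone of a non-enolisable ene-dione.

Step 21
Reactants: 24 furyl ketone and 28 6,6-dimethyl-2H-pyran-2,5(6H)-dione
Product: 30 aldol adduct, via lithium enolate 29 (not isolated)
Conditions: LiN(SiMe3)2, THF, −78 °C; then 28, −78 °C; then AcOH, −78 °C
Reagents that add atoms: none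
Why: Intermolecular aldol addition (the key fragment union) in which LiN(SiMe3)2 deprotonates the only enolisable position of 24, the acetyl methyl group, and at −78 °C the lithium enolate is expected to add 1,2 to the non-enolisable ketone of 28, which is activated by the α-acyloxy carbon and the ene-dione, the tertiary carbinol so formed being eliminated in step 22.

Step 22
Reactants: 30 aldol adduct
Product: 31 TBS ether of the target
Conditions: methyl N-(triethylammoniosulfonyl)carbamate (Burgess reagent), toluene, 50 °C
Reagents that add atoms: none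
Why: Burgess dehydration (syn elimination of the sulfamate ester) can only use the CH2 group next to the ketone and gives the cross-conjugated exocyclic alkene with the acyl group trans to the gem-dimethyl carbon (E), which is the less strained transition state and the thermodynamically preferred geometry.

Step 23
Reactants: 31 TBS ether of the target
Product: 32 CNP0293135.1
Conditions: HF·pyridine, pyridine, THF, 0 °C to rt
Reagents that add atoms: none
Why: Fluoride-mediated desilylation under buffered acidic conditions removes the TBS ether without opening the glycidic epoxide or adding to the dienone lactone, and gives the target with all six stereocentres and the E alkene in place.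

**Compound list**

1 | (S)-(+)-carvone, (5S)-2-methyl-5-(prop-1-en-2-yl)cyclohex-2-en-1-one | CC1=CC[C@@H](CC1=O)C(C)=C | starting material
2 | lithium α′-dienolate of 1 (O–Li on C1, C1=C6 and C2=C3) | [Li]OC1=C[C@@H](C(C)=C)CC=C1C | intermediate
3 | trans-6-methylcarvone, (5S,6R)-2,6-dimethyl-5-(prop-1-en-2-yl)cyclohex-2-en-1-one (major epimer) | O=C1[C@H](C)[C@@H](C(C)=C)CC=C1C | intermediate
4 | lithium α′-dienolate of 3 (C1=C6 tetrasubstituted) | [Li]OC1=C(C)[C@@H](C(C)=C)CC=C1C | intermediate
5 | 6β-[(benzyloxy)methyl]-2,6α-dimethyl-5α-(prop-1-en-2-yl)cyclohex-2-en-1-one | O=C1[C@](C)(COCc2ccccc2)[C@@H](C(C)=C)CC=C1C | intermediate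
6 | bromomagnesium C1=C2 enolate carrying the 3β-vinyl group | Br[Mg]OC=1[C@](C)(COCc2ccccc2)[C@@H](C(C)=C)C[C@H](C=C)C=1C | intermediate
7 | 6β-[(benzyloxy)methyl]-2α-(1-hydroxyethyl)-2β,6α-dimethyl-5α-(prop-1-en-2-yl)-3β-vinylcyclohexan-1-one (carbinol epimers) | O=C1[C@](C)(COCc2ccccc2)[C@@H](C(C)=C)C[C@H](C=C)[C@@]1(C)C(C)O | intermediate
8 | 2α-(1-acetoxyethyl) analogue of 7 | O=C1[C@](C)(COCc2ccccc2)[C@@H](C(C)=C)C[C@H](C=C)[C@@]1(C)C(C)OC(C)=O | intermediate
9 | 3β-acetyl-2α-(1-acetoxyethyl)-6β-[(benzyloxy)methyl]-2β,6α-dimethyl-5α-(prop-1-en-2-yl)cyclohexan-1-one | O=C1[C@](C)(COCc2ccccc2)[C@@H](C(C)=C)C[C@H](C(C)=O)[C@@]1(C)C(C)OC(C)=O | intermediate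
10 | 9 with the isopropenyl group converted into a 1-hydroperoxy-1-methoxyethyl group | O=C1[C@](C)(COCc2ccccc2)[C@@H](C(C)(OC)OO)C[C@H](C(C)=O)[C@@]1(C)C(C)OC(C)=O | intermediate
11 | 3β-acetyl-2α-(1-acetoxyethyl)-6β-[(benzyloxy)methyl]-2β,6α-dimethylcyclohexan-1-one | O=C1[C@](C)(COCc2ccccc2)CC[C@H](C(C)=O)[C@@]1(C)C(C)OC(C)=O | intermediate
12 | 2α-(1-acetoxyethyl)-6β-[(benzyloxy)methyl]-3β-[(1R)-1-hydroxyethyl]-2β,6α-dimethylcyclohexan-1-one | O=C1[C@](C)(COCc2ccccc2)CC[C@H]([C@@H](C)O)[C@@]1(C)C(C)OC(C)=O | intermediate
13 | tert-butyldimethylsilyl ether of 12 | O=C1[C@](C)(COCc2ccccc2)CC[C@H]([C@@H](C)O[Si](C)(C)C(C)(C)C)[C@@]1(C)C(C)OC(C)=O | intermediate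
14 | 2α-(1-acetoxyethyl)-6β-(hydroxymethyl)-2β,6α-dimethyl-3β-[(1R)-1-(tert-butyldimethylsilyloxy)ethyl]cyclohexan-1-one | O=C1[C@](C)(CO)CC[C@H]([C@@H](C)O[Si](C)(C)C(C)(C)C)[C@@]1(C)C(C)OC(C)=O | intermediate
15 | bromoacetate ester of the primary alcohol of 14 | O=C1[C@](C)(COC(=O)CBr)CC[C@H]([C@@H](C)O[Si](C)(C)C(C)(C)C)[C@@]1(C)C(C)OC(C)=O | intermediate
16 | β-hydroxy δ-lactone: 4a-hydroxy-perhydroisochromen-3-one with 5-(1-acetoxyethyl), 5,8a-dimethyl and 6-[(1R)-1-(TBSO)ethyl] groups (C4a epimer unassigned) | OC12CC(=O)OC[C@]1(C)CC[C@H]([C@@H](C)O[Si](C)(C)C(C)(C)C)[C@@]2(C)C(C)OC(C)=O | intermediate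
17 | α,β-unsaturated δ-lactone (C4=C4a isochromen-3-one) obtained by dehydration of 16 | O=C1OC[C@]2(C)CC[C@H]([C@@H](C)O[Si](C)(C)C(C)(C)C)[C@@](C)(C(C)OC(C)=O)C2=C1 | intermediate
18 | 4,4a-epoxide of 17, epoxide oxygen on the β face | O=C1OC[C@]2(C)CC[C@H]([C@@H](C)O[Si](C)(C)C(C)(C)C)[C@@](C)(C(C)OC(C)=O)[C@]23O[C@H]13 | intermediate
19 | lithium 4-(hydroxymethyl)-8-(1-hydroxyethyl)-4,8-dimethyl-7-[(1R)-1-(TBSO)ethyl]-1-oxaspiro[2.5]octane-2-carboxylate | [Li+].[O-]C(=O)[C@H]1O[C@@]12[C@](C)(CO)CC[C@H]([C@@H](C)O[Si](C)(C)C(C)(C)C)[C@@]2(C)C(C)O | intermediate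
20 | methyl ester of 19 | COC(=O)[C@H]1O[C@@]12[C@](C)(CO)CC[C@H]([C@@H](C)O[Si](C)(C)C(C)(C)C)[C@@]2(C)C(C)O | intermediate
21 | methyl 8-acetyl-4-formyl-4,8-dimethyl-7-[(1R)-1-(TBSO)ethyl]-1-oxaspiro[2.5]octane-2-carboxylate | COC(=O)[C@H]1O[C@@]12[C@](C)(C=O)CC[C@H]([C@@H](C)O[Si](C)(C)C(C)(C)C)[C@@]2(C)C(C)=O | intermediate
22 | 8-acetyl-2-(methoxycarbonyl)-4,8-dimethyl-7-[(1R)-1-(TBSO)ethyl]-1-oxaspiro[2.5]octane-4-carboxylic acid | COC(=O)[C@H]1O[C@@]12[C@](C)(C(O)=O)CC[C@H]([C@@H](C)O[Si](C)(C)C(C)(C)C)[C@@]2(C)C(C)=O | intermediate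
23 | acid chloride of 22 | COC(=O)[C@H]1O[C@@]12[C@](C)(C(Cl)=O)CC[C@H]([C@@H](C)O[Si](C)(C)C(C)(C)C)[C@@]2(C)C(C)=O | intermediate
24 | methyl 8-acetyl-4-(furan-3-carbonyl)-4,8-dimethyl-7-[(1R)-1-(TBSO)ethyl]-1-oxaspiro[2.5]octane-2-carboxylate | COC(=O)[C@H]1O[C@@]12[C@](C)(C(=O)c1ccoc1)CC[C@H]([C@@H](C)O[Si](C)(C)C(C)(C)C)[C@@]2(C)C(C)=O | intermediate
25 | 2-acetylfuran | CC(=O)c1ccco1 | starting material
26 | 2-(furan-2-yl)propan-2-ol | CC(C)(O)c1ccco1 | intermediate
27 | 6-hydroxy-2,2-dimethyl-2H-pyran-3(6H)-one (racemic lactol) | OC1C=CC(=O)C(C)(C)O1 | intermediate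
28 | 6,6-dimethyl-2H-pyran-2,5(6H)-dione | O=C1C=CC(=O)C(C)(C)O1 | intermediate
29 | lithium enolate of the acetyl group of 24 | COC(=O)[C@H]1O[C@@]12[C@](C)(C(=O)c1ccoc1)CC[C@H]([C@@H](C)O[Si](C)(C)C(C)(C)C)[C@@]2(C)C(=C)O[Li] | intermediate
30 | aldol adduct: 24 with the acetyl CH3 joined to C5 of 28 as a tertiary carbinol, 8-[2-(3-hydroxy-2,2-dimethyl-6-oxo-3,6-dihydro-2H-pyran-3-yl)acetyl] (carbinol epimers) | COC(=O)[C@H]1O[C@@]12[C@](C)(C(=O)c1ccoc1)CC[C@H]([C@@H](C)O[Si](C)(C)C(C)(C)C)[C@@]2(C)C(=O)CC1(O)C=CC(=O)OC1(C)C | intermediate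
31 | tert-butyldimethylsilyl ether of the target, 8-[(E)-2-(2,2-dimethyl-6-oxo-2H-pyran-3(6H)-ylidene)acetyl] | COC(=O)[C@H]1O[C@@]12[C@](C)(C(=O)c1ccoc1)CC[C@H]([C@@H](C)O[Si](C)(C)C(C)(C)C)[C@@]2(C)C(=O)/C=C1\C=CC(=O)OC1(C)C | intermediate
32 | CNP0293135.1, methyl 8-[(E)-2-(2,2-dimethyl-6-oxo-2H-pyran-3(6H)-ylidene)acetyl]-4-(furan-3-carbonyl)-7-[(1R)-1-hydroxyethyl]-4,8-dimethyl-1-oxaspiro[2.5]octane-2-carboxylate | COC(=O)[C@H]1O[C@@]12[C@](C)(C(=O)c1ccoc1)CC[C@H]([C@@H](C)O)[C@@]2(C)C(=O)/C=C1\C=CC(=O)OC1(C)C | target

**Totals and weak points**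

Total step count: 23. Longest linear sequence: 20 steps (steps 1 to 17, then 21 to 23); steps 18 to 20 form the three-step side branch to 28.

Step 11 is the most exposed step. The ring carbonyl is flanked by two quaternary carbons, so the samarium enolate may simply be protonated instead of adding. The fallback sets out from 14 and comes back at 16. Lithium ethoxyacetylide (LiC≡COEt, 3 equiv, with CeCl3, THF, −78 to 0 °C) is the smallest available acetate equivalent and adds to the hindered ketone to give the ethoxyalkynyl diol F1. Heating F1 in xylene at about 130 °C with Bu3N releases ethene in a retro-ene reaction, and the resulting ketene is trapped by the neighbouring primary alcohol, which closes the δ-lactone and delivers 16.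

Step 13 may be slow on the hindered alkene or may give the α-epoxide. The fallback sets out from 17 and comes back at 20, and replaces substrate control by reagent control. LiAlH4 (THF, 0 °C) reduces the lactone and the acetate to the allylic triol F2. Sharpless asymmetric epoxidation with stoichiometric Ti(OiPr)4, diethyl tartrate of the appropriate handedness and t-BuOOH (CH2Cl2, −20 °C) puts the oxygen on the β face and gives the epoxy triol F3. Oxidative lactonisation with 2,2,6,6-tetramethylpiperidin-1-oxyl and PhI(OAc)2 starts at the less hindered epoxy carbinol and gives the epoxy lactone with a free side-chain carbinol F4, which under the conditions of step 14 gives 20.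

Step 21 may suffer conjugate addition of the enolate to the ene-dione or decomposition of 28 under basic conditions. The fallback sets out from 24 (partner made from 27) and comes back at 31; it keeps the aldol union but uses a less electrophilic partner. Lactol 27 is converted with MeOH, HC(OMe)3 and catalytic pyridinium p-toluenesulfonate into the methyl acetal F5, a simple enone. Enolate 29 (transmetallated with CeCl3) adds 1,2 to its ketone to give the aldol adduct F6, and Burgess dehydration gives the dienone acetal F7. Mild hydrolysis (pyridinium p-toluenesulfonate, acetone/H2O) gives the lactol F8, and MnO2 in CH2Cl2 oxidises it to lactone 31.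

**Further compounds**

F1 | step 11 | ethoxyalkynyl diol (1-(ethoxyethynyl)cyclohexan-1-ol from 14, carbinol epimer unassigned) | CCOC#CC1(O)[C@](C)(CO)CC[C@H]([C@@H](C)O[Si](C)(C)C(C)(C)C)[C@@]1(C)C(C)OC(C)=O
F2 | step 13 | allylic triol (2-hydroxyethylidene cyclohexane, CH2OH cis to C6) | OC/C=C1\[C@](C)(CO)CC[C@H]([C@@H](C)O[Si](C)(C)C(C)(C)C)[C@@]1(C)C(C)O
F3 | step 13 | β-epoxy triol (2-(hydroxymethyl)-1-oxaspiro[2.5]octane) | OC[C@H]1O[C@@]12[C@](C)(CO)CC[C@H]([C@@H](C)O[Si](C)(C)C(C)(C)C)[C@@]2(C)C(C)O
F4 | step 13 | β-epoxy δ-lactone with free side-chain carbinol (deacetyl 18) | O=C1OC[C@]2(C)CC[C@H]([C@@H](C)O[Si](C)(C)C(C)(C)C)[C@@](C)(C(C)O)[C@]23O[C@H]13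
F5 | step 21 | 6-methoxy-2,2-dimethyl-2H-pyran-3(6H)-one | COC1C=CC(=O)C(C)(C)O1
F6 | step 21 | aldol adduct of 24 with F5 (tertiary carbinol, methyl acetal) | COC(=O)[C@H]1O[C@@]12[C@](C)(C(=O)c1ccoc1)CC[C@H]([C@@H](C)O[Si](C)(C)C(C)(C)C)[C@@]2(C)C(=O)CC1(O)C=CC(OC)OC1(C)C
F7 | step 21 | dienone methyl acetal | COC(=O)[C@H]1O[C@@]12[C@](C)(C(=O)c1ccoc1)CC[C@H]([C@@H](C)O[Si](C)(C)C(C)(C)C)[C@@]2(C)C(=O)/C=C1\C=CC(OC)OC1(C)C
F8 | step 21 | dienone lactol | COC(=O)[C@H]1O[C@@]12[C@](C)(C(=O)c1ccoc1)CC[C@H]([C@@H](C)O[Si](C)(C)C(C)(C)C)[C@@]2(C)C(=O)/C=C1\C=CC(O)OC1(C)C
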